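**Plan**

- Feature: each half holds a tetrahydropyran (O1, C2 carrying the cyclopentyl group, C3, C4, C5, C6). C5 bears an exocyclic double bond to C7, and the chain carbon C8 lies on the same side as C6. An alkene silylated at C5 can store this geometry and pass it on when C6 is attached.
- Retrosynthesis: the two silyl ethers are removed, then both C5–C6 bonds are cut (oxocarbenium/vinylsilane closure), then both C3–C4 bonds (methyl-ketone enolate plus allylic bromide). This leaves a C8 bis(vinylsilane) dibromide from hexa-1,5-diyne and two cyclopentyl methyl ketones that are epimers at the isopropenyl carbon.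
- Forward: dibromide 6 is made in three steps. One enol triflate 9 from cyclopent-2-en-1-one feeds both ketones: the left one (14) by coupling, epoxidation and hydride opening, the right one (19) by triflate reduction, epoxidation and cuprate opening. Two alkylations join the chain, the ketones are reduced, MEM ethers are made, both pyran rings close in one operation, and the silyl ethers are removed.
- Stereochemistry: the ring carbon bearing the side chain comes from an asymmetric conjugate vinylation. The ring carbinol and isopropenyl carbons come from anti opening of an epoxide by hydride (cis, left) or by carbon (trans, right). The two pyran C2 carbinols come from Felkin–Anh reduction. Both alkene geometries come from syn-hydroalumination and are kept in the ipso-substitution of silicon.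

Key step: step 19

Assumption: the (S,R,R)-phosphoramidite in step 4 is taken to give the (3R)-triflate 9; if it delivers the vinyl group to the other face, its enantiomer is used.

**Route**

Step 1
Reactants: 1 hexa-1,5-diyne
Product: 2 1,6-bis(trimethylsilyl)hexa-1,5-diyne
Conditions: n-BuLi, THF, −78 °C; Me3SiCl, −78 °C → rt
Reagents that add atoms: chlorotrimethylsilane, C[Si](C)(C)Cl
Why: Acetylide formation and C-silylation should be clean because the two terminal alkyne C–H bonds are the only acidic sites.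

Step 2
Reactants: 2 1,6-bis(trimethylsilyl)hexa-1,5-diyne
Product: 5 (2Z,6Z)-2,7-bis(trimethylsilyl)octa-2,6-diene-1,8-diol, via bis(vinylalane) 3 (not isolated), via dilithium bis(alanate) 4 (not isolated)
Conditions: i-Bu2AlH, Et2O–hexane, 40 °C; MeLi, 0 °C; (CH2O)n, 0 °C → rt; aq. Rochelle salt
Reagents that add atoms: paraformaldehyde (as formaldehyde), C=O
Why: Syn-hydroalumination of a silylalkyne in a donor solvent puts aluminium on the silicon-bearing carbon cis to the new vinylic hydrogen, and hydroxymethylation of the derived alanate occurs with retention, so each alkene should have silicon cis to the chain.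

Step 3
Reactants: 5 (2Z,6Z)-2,7-bis(trimethylsilyl)octa-2,6-diene-1,8-diol
Product: 6 (2Z,6Z)-1,8-dibromo-2,7-bis(trimethylsilyl)octa-2,6-diene
Conditions: CBr4, PPh3, CH2Cl2, 0 °C
Reagents that add atoms: tetrabromomethane, BrC(Br)(Br)Br
Why: Appel bromination converts the primary allylic alcohols into bromides under neutral conditions that should leave the vinylsilanes and their geometry untouched.

Step 4
Reactants: 7 cyclopent-2-en-1-one
Product: 9 (3R)-3-ethenylcyclopent-1-en-1-yl trifluoromethanesulfonate, via aluminium enolate 8 (not isolated)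
Conditions: CH2=CHMgBr, Me2AlCl, Et2O, 0 °C; CuBr·SMe2 (5 mol%), (S,R,R)-binaphthyl bis(1-phenylethyl)phosphoramidite (10 mol%), 7, −30 °C; Tf2O, −30 → 0 °C
Reagents that add atoms: vinylmagnesium bromide, C=C[Mg]Br; trifluoromethanesulfonic anhydride, O=S(=O)(OS(=O)(=O)C(F)(F)F)C(F)(F)F
Why: Copper-catalysed asymmetric conjugate addition of an alkenylaluminium reagent sets the ring stereocentre under ligand control, and O-triflation of the regiodefined aluminium enolate fixes the double bond between the former carbonyl carbon and the carbon next to the new stereocentre.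

Step 5
Reactants: 9 (3R)-3-ethenylcyclopent-1-en-1-yl trifluoromethanesulfonate
Product: 10 (3R)-3-ethenyl-1-(prop-1-en-2-yl)cyclopent-1-ene
Conditions: isopropenyl-B(pin), Pd(PPh3)4 (5 mol%), K3PO4, dioxane–H2O, 60 °C
Reagents that add atoms: 4,4,5,5-tetramethyl-2-(prop-1-en-2-yl)-1,3,2-dioxaborolane, CC(=C)B1OC(C)(C)C(C)(C)O1
Why: Suzuki–Miyaura coupling of an enol triflate with an alkenylboronate is mild enough that the doubly allylic stereocentre should survive.

Step 6
Reactants: 10 (3R)-3-ethenyl-1-(prop-1-en-2-yl)cyclopent-1-ene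
Product: 11 (1R,4R,5R)-4-ethenyl-1-(prop-1-en-2-yl)-6-oxabicyclo[3.1.0]hexane
Conditions: D-fructose-derived Shi ketone (30 mol%), Oxone (2KHSO5·KHSO4·K2SO4), K2CO3, Bu4NHSO4, MeCN–CH2(OMe)2–aq. Na2B4O7, 0 °C
Reagents that add atoms: potassium peroxymonosulfate, [K+].[O-]S(=O)(=O)OO
Why: Shi epoxidation oxidises the trisubstituted ring alkene of the conjugated diene, and by analogy with 1-arylcycloalkenes this ketone should deliver oxygen to the face opposite the ethenyl group, which is also the less hindered face, so catalyst and substrate are matched in setting the ring carbinol carbon.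

Step 7
Reactants: 11 (1R,4R,5R)-4-ethenyl-1-(prop-1-en-2-yl)-6-oxabicyclo[3.1.0]hexane
Product: 12 (1R,2R,5R)-2-ethenyl-5-(prop-1-en-2-yl)cyclopentan-1-ol
Conditions: Pd2(dba)3·CHCl3 (2.5 mol%), n-Bu3P, HCO2H, Et3N, dioxane, rt
Reagents that add atoms: none
Why: Palladium-catalysed formate hydrogenolysis of an alkenyloxirane ionises the tertiary allylic C–O bond with inversion and transfers hydride from palladium to the ring carbon, so hydrogen should enter anti to the departing oxygen and leave the isopropenyl group cis to the hydroxyl.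

Step 8
Reactants: 12 (1R,2R,5R)-2-ethenyl-5-(prop-1-en-2-yl)cyclopentan-1-ol
Product: 13 tert-butyl{[(1R,2R,5R)-2-ethenyl-5-(prop-1-en-2-yl)cyclopentyl]oxy}dimethylsilane
Conditions: t-BuMe2SiOTf, 2,6-lutidine, CH2Cl2, −78 → 0 °C
Reagents that add atoms: tert-butyldimethylsilyl trifluoromethanesulfonate, CC(C)(C)[Si](C)(C)OS(=O)(=O)C(F)(F)F
Why: O-Silylation with the silyl triflate should protect the hindered secondary alcohol without touching the alkenes.

Step 9
Reactants: 13 tert-butyl{[(1R,2R,5R)-2-ethenyl-5-(prop-1-en-2-yl)cyclopentyl]oxy}dimethylsilane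
Product: 14 1-[(1S,2S,3R)-2-{[tert-butyl(dimethyl)silyl]oxy}-3-(prop-1-en-2-yl)cyclopentyl]ethan-1-one
Conditions: PdCl2 (10 mol%), CuCl, O2 (1 atm), DMF–H2O, rt
Reagents that add atoms: water, O
Why: Tsuji–Wacker oxidation with divalent palladium turns the monosubstituted alkene into the methyl ketone, while the 1,1-disubstituted isopropenyl group is inert under these conditions.

Step 10
Reactants: 9 (3R)-3-ethenylcyclopent-1-en-1-yl trifluoromethanesulfonate
Product: 15 (3R)-3-ethenylcyclopent-1-ene
Conditions: Pd(OAc)2 (3 mol%), PPh3, HCO2H, n-Bu3N, DMF, 60 °C; extracted into pentane and kept in solution (volatile)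
Reagents that add atoms: none
Why: Palladium-catalysed formate reduction of an enol triflate replaces the triflate by hydrogen without moving the double bond or touching the stereocentre.

Step 11
Reactants: 15 (3R)-3-ethenylcyclopent-1-ene
Product: 16 (1R,2R,5S)-2-ethenyl-6-oxabicyclo[3.1.0]hexane
Conditions: mCPBA, NaHCO3, CH2Cl2–pentane, 0 °C
Reagents that add atoms: 3-chloroperoxybenzoic acid, O=C(OO)c1cccc(Cl)c1
Why: Prilezhaev epoxidation prefers the strained cis-disubstituted ring alkene over the vinyl group and should approach mainly anti to the allylic ethenyl substituent, which sets the ring carbinol carbon; the minor cis epoxide is removed after step 12.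

Step 12
Reactants: 16 (1R,2R,5S)-2-ethenyl-6-oxabicyclo[3.1.0]hexane
Product: 17 (1R,2R,5S)-2-ethenyl-5-(prop-1-en-2-yl)cyclopentan-1-ol
Conditions: CH2=C(CH3)MgBr, CuBr·SMe2 (10 mol%), THF, −30 → 0 °C
Reagents that add atoms: isopropenylmagnesium bromide, CC(=C)[Mg]Br
Why: Copper-catalysed Grignard opening of the epoxide is an anti SN2 attack at the ring carbon remote from the ethenyl-bearing carbon, which should place the isopropenyl group trans to the hydroxyl.

Step 13
Reactants: 17 (1R,2R,5S)-2-ethenyl-5-(prop-1-en-2-yl)cyclopentan-1-ol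
Product: 18 tert-butyl{[(1R,2R,5S)-2-ethenyl-5-(prop-1-en-2-yl)cyclopentyl]oxy}dimethylsilane
Conditions: t-BuMe2SiOTf, 2,6-lutidine, CH2Cl2, −78 → 0 °C
Reagents that add atoms: tert-butyldimethylsilyl trifluoromethanesulfonate, CC(C)(C)[Si](C)(C)OS(=O)(=O)C(F)(F)F
Why: O-Silylation with the silyl triflate should protect the alcohol flanked by two trans substituents.

Step 14
Reactants: 18 tert-butyl{[(1R,2R,5S)-2-ethenyl-5-(prop-1-en-2-yl)cyclopentyl]oxy}dimethylsilane
Product: 19 1-[(1S,2S,3S)-2-{[tert-butyl(dimethyl)silyl]oxy}-3-(prop-1-en-2-yl)cyclopentyl]ethan-1-one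
Conditions: PdCl2 (10 mol%), CuCl, O2 (1 atm), DMF–H2O, rt
Reagents that add atoms: water, O
Why: Tsuji–Wacker oxidation is again selective for the monosubstituted alkene and should give the methyl ketone with the acetyl group already trans to the silyloxy group.

Step 15
Reactants: 14 left methyl ketone; 6 (2Z,6Z)-1,8-dibromo-2,7-bis(trimethylsilyl)octa-2,6-diene
Product: 21 (4Z,8Z)-10-bromo-1-[cyclopentyl group of 14]-4,9-bis(trimethylsilyl)deca-4,8-dien-1-one, via lithium enolate 20 (not isolated)
Conditions: LiN(i-Pr)2, THF, −78 °C; 6 (4 equiv), DMPU, −78 → −30 °C; excess 6 recovered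
Reagents that add atoms: none
Why: Kinetic deprotonation occurs at the methyl group and the lithium enolate undergoes SN2 alkylation with the allylic bromide, while the excess of symmetrical dibromide suppresses reaction at both ends.

Step 16
Reactants: 19 right methyl ketone; 21 bromo ketone
Product: 23 (4Z,8Z)-1-[cyclopentyl group of 14]-12-[cyclopentyl group of 19]-4,9-bis(trimethylsilyl)dodeca-4,8-diene-1,12-dione, via lithium enolate 22 (not isolated)
Conditions: LiN(i-Pr)2, THF, −78 °C; 21, DMPU, −78 → −30 °C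
Reagents that add atoms: none
Why: The same kinetic enolate alkylation with the remaining allylic bromide joins the second, epimeric cyclopentane to the chain.

Step 17
Reactants: 23 diketone
Product: 24 (1R,4Z,8Z,12R)-diol corresponding to 23
Conditions: LiBH(s-Bu)3, THF, −78 °C; aq. NH4Cl
Reagents that add atoms: none
Why: In this Felkin–Anh-controlled reduction by a bulky borohydride, hydride should attack each ketone anti to the ring carbon that carries the silyloxy group, giving both carbinols (R) and 1,3-syn to the ring oxygen.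

Step 18
Reactants: 24 diol
Product: 25 bis(2-methoxyethoxymethyl) ether of 24
Conditions: MEMCl, i-Pr2NEt, Bu4NI (cat.), CH2Cl2, 40 °C
Reagents that add atoms: 2-methoxyethoxymethyl chloride, COCCOCCl
Why: O-Alkylation with the alkoxymethyl chloride and a hindered amine base converts both secondary alcohols into the acetals that will serve as oxocarbenium precursors.

Step 19
Reactants: 25 bis(MEM) ether
Product: 27 bis(tert-butyldimethylsilyl) ether of the target, via bis(oxocarbenium) ion 26 (not isolated)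
Conditions: SnCl4, 2,6-di-tert-butyl-4-methylpyridine, CH2Cl2, −20 °C; aq. NaHCO3
Reagents that add atoms: none
Why: SnCl4 chelates each MEM ether and ionises it to an O1=CH2 oxocarbenium ion, whose carbon (the future C6) attacks the silicon-bearing alkene carbon C5. The resulting C7 cation is stabilised by the β C–Si bond and loses Me3Si to chloride, which restores the C5=C7 double bond with C6 standing where silicon stood. The closest known reaction type is the vinylsilane-terminated cyclisation of oxocarbenium ions derived from alkoxymethyl ethers to alkylidene oxacycles. Both tetrahydropyran rings close in the 6-exo-trig mode, and no stereocentre is created. The step needs ipso regioselectivity and retention of alkene geometry, both secured by the β-silicon effect. It also needs six-membered closure to outrun attack by the isopropenyl groups, which could only react through eight-membered transition states, and the hindered pyridine keeps adventitious acid from the silyl ethers.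

Step 20
Reactants: 27 bis(silyl) ether of the target
Product: 28 target CNP0267443.2
Conditions: Bu4NF, THF, rt → 45 °C
Reagents that add atoms: none
Why: Fluoride-mediated Si–O cleavage should free both cyclopentanols without affecting the allylic ethers or the alkenes.

**Compound list**

1 | hexa-1,5-diyne | C#CCCC#C | starting material
2 | 1,6-bis(trimethylsilyl)hexa-1,5-diyne | C[Si](C)(C)C#CCCC#C[Si](C)(C)C | intermediate
3 | (1Z,5Z)-1,6-bis(diisobutylalumanyl)-1,6-bis(trimethylsilyl)hexa-1,5-diene | CC(C)C[Al](CC(C)C)/C(=C/CC/C=C(/[Al](CC(C)C)CC(C)C)[Si](C)(C)C)[Si](C)(C)C | intermediate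
4 | dilithium salt of the bis(methylalanate) of 3 | [Li+].[Li+].CC(C)C[Al-](C)(CC(C)C)/C(=C/CC/C=C(/[Al-](C)(CC(C)C)CC(C)C)[Si](C)(C)C)[Si](C)(C)C | intermediate
5 | (2Z,6Z)-2,7-bis(trimethylsilyl)octa-2,6-diene-1,8-diol | OC/C(=C/CC/C=C(/CO)[Si](C)(C)C)[Si](C)(C)C | intermediate
6 | (2Z,6Z)-1,8-dibromo-2,7-bis(trimethylsilyl)octa-2,6-diene | BrC/C(=C/CC/C=C(/CBr)[Si](C)(C)C)[Si](C)(C)C | intermediate
7 | cyclopent-2-en-1-one | O=C1CCC=C1 | starting material
8 | {[(3R)-3-ethenylcyclopent-1-en-1-yl]oxy}dimethylalumane | C=C[C@H]1CCC(O[Al](C)C)=C1 | intermediate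
9 | (3R)-3-ethenylcyclopent-1-en-1-yl trifluoromethanesulfonate | C=C[C@H]1CCC(OS(=O)(=O)C(F)(F)F)=C1 | intermediate
10 | (3R)-3-ethenyl-1-(prop-1-en-2-yl)cyclopent-1-ene | C=C[C@H]1CCC(C(C)=C)=C1 | intermediate
11 | (1R,4R,5R)-4-ethenyl-1-(prop-1-en-2-yl)-6-oxabicyclo[3.1.0]hexane (epoxide oxygen trans to ethenyl) | C=C[C@H]1CC[C@]2(C(C)=C)O[C@H]12 | intermediate
12 | (1R,2R,5R)-2-ethenyl-5-(prop-1-en-2-yl)cyclopentan-1-ol (OH trans to ethenyl, cis to isopropenyl) | C=C(C)[C@H]1CC[C@H](C=C)[C@H]1O | intermediate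
13 | tert-butyldimethylsilyl ether of 12 | C=C(C)[C@H]1CC[C@H](C=C)[C@H]1O[Si](C)(C)C(C)(C)C | intermediate
14 | 1-[(1S,2S,3R)-2-{[tert-butyl(dimethyl)silyl]oxy}-3-(prop-1-en-2-yl)cyclopentyl]ethan-1-one | C=C(C)[C@H]1CC[C@H](C(C)=O)[C@H]1O[Si](C)(C)C(C)(C)C | intermediate
15 | (3R)-3-ethenylcyclopent-1-ene | C=C[C@H]1CCC=C1 | intermediate
16 | (1R,2R,5S)-2-ethenyl-6-oxabicyclo[3.1.0]hexane (epoxide oxygen trans to ethenyl) | C=C[C@H]1CC[C@@H]2O[C@H]12 | intermediate
17 | (1R,2R,5S)-2-ethenyl-5-(prop-1-en-2-yl)cyclopentan-1-ol (OH trans to both neighbours) | C=C(C)[C@@H]1CC[C@H](C=C)[C@H]1O | intermediate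
18 | tert-butyldimethylsilyl ether of 17 | C=C(C)[C@@H]1CC[C@H](C=C)[C@H]1O[Si](C)(C)C(C)(C)C | intermediate
19 | 1-[(1S,2S,3S)-2-{[tert-butyl(dimethyl)silyl]oxy}-3-(prop-1-en-2-yl)cyclopentyl]ethan-1-one | C=C(C)[C@@H]1CC[C@H](C(C)=O)[C@H]1O[Si](C)(C)C(C)(C)C | intermediate
20 | lithium enolate of 14 (methyl side) | C=C(C)[C@H]1CC[C@H](C(=C)O[Li])[C@H]1O[Si](C)(C)C(C)(C)C | intermediate
21 | (4Z,8Z)-10-bromo-1-[(1S,2S,3R)-2-silyloxy-3-isopropenylcyclopentyl]-4,9-bis(trimethylsilyl)deca-4,8-dien-1-one | C=C(C)[C@H]1CC[C@H](C(=O)CC/C(=C/CC/C=C(/CBr)[Si](C)(C)C)[Si](C)(C)C)[C@H]1O[Si](C)(C)C(C)(C)C | intermediate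
22 | lithium enolate of 19 (methyl side) | C=C(C)[C@@H]1CC[C@H](C(=C)O[Li])[C@H]1O[Si](C)(C)C(C)(C)C | intermediate
23 | (4Z,8Z)-4,9-bis(trimethylsilyl)dodeca-4,8-diene-1,12-dione carrying the cyclopentyl group of 14 at C1 and that of 19 at C12 | C=C(C)[C@H]1CC[C@H](C(=O)CC/C(=C/CC/C=C(/CCC(=O)[C@H]2CC[C@@H](C(=C)C)[C@@H]2O[Si](C)(C)C(C)(C)C)[Si](C)(C)C)[Si](C)(C)C)[C@H]1O[Si](C)(C)C(C)(C)C | intermediate
24 | (1R,12R)-diol of 23 (each carbinol 1,3-syn to the ring silyloxy group) | C=C(C)[C@H]1CC[C@H]([C@H](O)CC/C(=C/CC/C=C(/CC[C@H]([C@H]2CC[C@@H](C(=C)C)[C@@H]2O[Si](C)(C)C(C)(C)C)O)[Si](C)(C)C)[Si](C)(C)C)[C@H]1O[Si](C)(C)C(C)(C)C | intermediate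
25 | bis(2-methoxyethoxymethyl) ether of 24 | C=C(C)[C@H]1CC[C@H]([C@H](OCOCCOC)CC/C(=C/CC/C=C(/CC[C@H]([C@H]2CC[C@@H](C(=C)C)[C@@H]2O[Si](C)(C)C(C)(C)C)OCOCCOC)[Si](C)(C)C)[Si](C)(C)C)[C@H]1O[Si](C)(C)C(C)(C)C | intermediate
26 | bis(oxocarbenium) ion from 25 (both C2 oxygens as O=CH2 cations) | C=C(C)[C@H]1CC[C@H]([C@H]([O+]=C)CC/C(=C/CC/C=C(/CC[C@H]([C@H]2CC[C@@H](C(=C)C)[C@@H]2O[Si](C)(C)C(C)(C)C)[O+]=C)[Si](C)(C)C)[Si](C)(C)C)[C@H]1O[Si](C)(C)C(C)(C)C | intermediate
27 | bis(tert-butyldimethylsilyl) ether of the target (both exocyclic alkenes Z) | C=C(C)[C@H]1CC[C@H]([C@H]2CC/C(=C/CC/C=C3/CC[C@H]([C@H]4CC[C@@H](C(=C)C)[C@@H]4O[Si](C)(C)C(C)(C)C)OC3)CO2)[C@H]1O[Si](C)(C)C(C)(C)C | intermediate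
28 | CNP0267443.2 | C=C(C)[C@H]1CC[C@H]([C@H]2CC/C(=C/CC/C=C3/CC[C@H]([C@H]4CC[C@@H](C(=C)C)[C@@H]4O)OC3)CO2)[C@H]1O | target

**Step count and risks**

Total: 20 steps. Longest linear sequence: 12 steps (7 → 28 through steps 4–9 and 15–20).

Step 4. The vinyl transfer may show poor facial selectivity, or the aluminium enolate may be trapped incompletely at oxygen. The fallback sets out from 7: a rhodium-catalysed Hayashi–Miyaura addition of potassium vinyltrifluoroborate ([Rh(acac)(C2H4)2], (S)-BINAP, dioxane–water) should give (3S)-3-ethenylcyclopentan-1-one F1, for which the sense of induction with this ligand class is well established. Kinetic deprotonation (LiN(SiMe3)2, THF, −78 °C) and triflation with PhNTf2 would then give 9 together with its regioisomer (4S)-4-ethenylcyclopent-1-en-1-yl trifluoromethanesulfonate F2, from which 9 is separated by chromatography. The route is rejoined at 9.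

Step 7. The allylpalladium intermediate has an unsubstituted terminus, so palladium may change ring face before hydride transfer, or hydride may go to the terminal carbon, and stereochemical fidelity would be lost. The fallback sets out from 15 and uses only SN2 steps. Bromohydrin formation (N-bromosuccinimide, DMSO–water) anti to the ethenyl group should give (1R,2R,3R)-2-bromo-3-ethenylcyclopentan-1-ol F3, and K2CO3 in methanol closes it to the cis epoxide (1S,2R,5R)-2-ethenyl-6-oxabicyclo[3.1.0]hexane F4. Opening with CH2=C(CH3)MgBr and CuBr·SMe2 gives (1S,2R,5R)-2-ethenyl-5-(prop-1-en-2-yl)cyclopentan-1-ol F5, whose carbinol is inverted in a Mitsunobu reaction (4-nitrobenzoic acid, PPh3, diisopropyl azodicarboxylate) to (1R,2R,5R)-2-ethenyl-5-(prop-1-en-2-yl)cyclopentyl 4-nitrobenzoate F6. Methanolysis (K2CO3, MeOH) returns to the route at 12.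

Step 16. Proton transfer between enolate 22 and the enolisable ketone of 21 may compete with alkylation and cause incomplete conversion and over-alkylation. The fallback sets out from 14 and 19 and uses azaenolates, which do not exchange protons with their products. Condensation with N,N-dimethylhydrazine gives the N,N-dimethylhydrazone of 14 F7 and the N,N-dimethylhydrazone of 19 F8. Lithiated F7 (LiN(i-Pr)2, THF) is alkylated with excess 6 to the bromo hydrazone F9, and lithiated F8 is alkylated with F9 to the bis(hydrazone) F10. Hydrolysis with aqueous Cu(OAc)2 in THF returns to the route at 23.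

**Further compounds**

F1 | step 4 | (3S)-3-ethenylcyclopentan-1-one | C=C[C@H]1CCC(=O)C1
F2 | step 4 | (4S)-4-ethenylcyclopent-1-en-1-yl trifluoromethanesulfonate | C=C[C@H]1CC=C(OS(=O)(=O)C(F)(F)F)C1
F3 | step 7 | (1R,2R,3R)-2-bromo-3-ethenylcyclopentan-1-ol | O[C@@H]1CC[C@H](C=C)[C@H]1Br
F4 | step 7 | (1S,2R,5R)-2-ethenyl-6-oxabicyclo[3.1.0]hexane | C=C[C@H]1CC[C@H]2O[C@@H]12
F5 | step 7 | (1S,2R,5R)-2-ethenyl-5-(prop-1-en-2-yl)cyclopentan-1-ol | C=C(C)[C@H]1CC[C@H](C=C)[C@@H]1O
F6 | step 7 | (1R,2R,5R)-2-ethenyl-5-(prop-1-en-2-yl)cyclopentyl 4-nitrobenzoate | C=C(C)[C@H]1CC[C@H](C=C)[C@H]1OC(=O)c1ccc(cc1)[N+](=O)[O-]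
F7 | step 16 | N,N-dimethylhydrazone of 14 | C=C(C)[C@H]1CC[C@H](/C(C)=N/N(C)C)[C@H]1O[Si](C)(C)C(C)(C)C
F8 | step 16 | N,N-dimethylhydrazone of 19 | C=C(C)[C@@H]1CC[C@H](/C(C)=N/N(C)C)[C@H]1O[Si](C)(C)C(C)(C)C
F9 | step 16 | N,N-dimethylhydrazone of 21 | C=C(C)[C@H]1CC[C@H](/C(=N/N(C)C)CC/C(=C/CC/C=C(/CBr)[Si](C)(C)C)[Si](C)(C)C)[C@H]1O[Si](C)(C)C(C)(C)C
F10 | step 16 | bis(N,N-dimethylhydrazone) of 23 | C=C(C)[C@H]1CC[C@H](/C(=N/N(C)C)CC/C(=C/CC/C=C(/CC/C(=N\N(C)C)[C@H]2CC[C@@H](C(=C)C)[C@@H]2O[Si](C)(C)C(C)(C)C)[Si](C)(C)C)[Si](C)(C)C)[C@H]1O[Si](C)(C)C(C)(C)C
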